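**Retrosynthetic overview**
- Labels: quinolinone A carries ring A (gem-dimethyl pyran, trans-fused to the cyclohexane); quinolinone B carries ring B (C-methyl pyran bridging the cyclohexane 1,3).
- Target ⇒ 4-hydroxy-1-methylquinolin-2-one + a ring B aldehyde bearing cis 2-oxoethyl and 2-methylprop-1-enyl arms, by a domino Knoevenagel/intramolecular hetero-Diels–Alder reaction that closes the cyclohexane and ring A together.
- Ring B aldehyde ⇒ the same quinolinone + the C10 trienal dehydrocitral, by an amine-catalysed asymmetric 1,6-C-addition/oxa-Michael annulation that sets the one controlling stereocentre.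
- Dehydrocitral ⇒ two molecules of prenal (vinylogous aldol condensation).
- Ring order: ring B first; then cyclohexane + ring A in one operation, the three remaining stereocentres following from the first.

The catalyst of step 2 is used as the enantiomer that gives the (R) benzylic centre.

**Step 1**
Reactants: 1 3-methylbut-2-enal (prenal; two molecules)
Product: 2 (2E,4E)-3,7-dimethylocta-2,4,6-trienal (dehydrocitral; the 2Z isomer is equally usable)
Conditions: KNH2 (0.5 equiv), NH3(l)/Et2O, −60 → −33 °C; NH4Cl
Reagents that add atoms: none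
Why: Vinylogous aldol condensation, in which the potassium dienolate of 1 adds through its γ-carbon to the aldehyde of a second molecule of 1 (the α-aldol is reversible, the γ-adduct is drained by E1cB loss of hydroxide to the conjugated trienal); no stereocentre is formed and the C2=C3 geometry is erased in step 2.

**Step 2**
Reactants: 2 (2E,4E)-3,7-dimethylocta-2,4,6-trienal; 3 4-hydroxy-1-methylquinolin-2(1H)-one
Product: 5 2-[(2S,4R)-2,6-dimethyl-4-(2-methylprop-1-en-1-yl)-5-oxo-3,4,5,6-tetrahydro-2H-pyrano[3,2-c]quinolin-2-yl]acetaldehyde, via open-chain enal 4 (not isolated)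
Conditions: 2-{bis[3,5-bis(trifluoromethyl)phenyl](trimethylsilyloxy)methyl}pyrrolidine (20 mol%, whichever enantiomer leads to (4R)-5), PhCO2H (20 mol%), CH2Cl2, rt, 48 h; short silica plug, used at once
Reagents that add atoms: none
Why: Proposed new method: the amine turns 2 into a trienyl iminium ion whose carbonyl carbon is screened by the catalyst and whose β- and ζ-carbons are fully substituted, so the enol carbon C3 of 3 adds at the only open electrophilic CH (δ, 1,6-addition) on the face left free by the diaryl(silyloxy)methyl group and sets the (R) benzylic centre; γ-protonation gives the iminium of enal 4, and the 4-OH then closes ring B by a reversible oxa-Michael addition (the thermodynamically preferred 2-quinolone isomer; 5 is drawn as the cis C2 epimer, and any trans epimer is carried along because the two interconvert by retro-oxa-Michael); the closest known reaction types are the aminocatalytic 1,6-Friedel–Crafts/1,4-oxa-Michael chroman annulation of hydroxyarenes with 2,4-dienals and the oxa-Michael closure of 2-methylchromans on β-methyl enal iminium ions.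

**Step 3**
Reactants: 5 2-[(2S,4R)-2,6-dimethyl-4-(2-methylprop-1-en-1-yl)-5-oxo-3,4,5,6-tetrahydro-2H-pyrano[3,2-c]quinolin-2-yl]acetaldehyde; 3 4-hydroxy-1-methylquinolin-2(1H)-one
Product: 7 target CNP0229685.7 (cyclohexane core; trans-fused ring A on quinolinone A; bridging ring B on quinolinone B; S at CH–CMe2; R at CH–quinolinone A; S at C(Me)–O; R at CH–quinolinone B), via Knoevenagel adduct 6 (not isolated)
Conditions: ethylenediammonium diacetate (20 mol%), 4 Å MS, toluene/MeCN 4:1, 100 °C, 24 h; 3 (1.1 equiv) added in portions
Reagents that add atoms: none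
Why: Tietze domino Knoevenagel/intramolecular hetero-Diels–Alder reaction, in which condensation at C3 of 3 gives the 3-alkylidene-quinoline-2,4-dione 6 and its ketone-side 1-oxadiene (more electrophilic than the amide side) adds across the 2-methylprop-1-enyl alkene held 1,3-diaxial to it on ring B (the peri lactam C=O favours the pseudoaxial benzylic arm) through the chair-like exo transition state with both new ring-fusion bonds equatorial; this closes the cyclohexane and ring A at once, sets the trans fusion (R at CH–quinolinone A, S at CH–CMe2) under control of the existing (R) centre, and fixes C(Me)–O as S because only the cis epimer of 5 can reach the transition state.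

**Compound list**
1 | 3-methylbut-2-enal (prenal) | CC(C)=CC=O | starting material
2 | (2E,4E)-3,7-dimethylocta-2,4,6-trienal (dehydrocitral) | CC(C)=C/C=C/C(C)=C/C=O | intermediate
3 | 4-hydroxy-1-methylquinolin-2(1H)-one | Cn1c(=O)cc(O)c2ccccc21 | starting material
4 | (2E,5R)-5-(4-hydroxy-1-methyl-2-oxo-1,2-dihydroquinolin-3-yl)-3,7-dimethylocta-2,6-dienal | O=C/C=C(C)/C[C@H](C=C(C)C)c1c(O)c2ccccc2n(C)c1=O | intermediate (not isolated)
5 | 2-[(2S,4R)-2,6-dimethyl-4-(2-methylprop-1-en-1-yl)-5-oxo-3,4,5,6-tetrahydro-2H-pyrano[3,2-c]quinolin-2-yl]acetaldehyde | O=CC[C@]1(C)C[C@H](C=C(C)C)c2c(c3ccccc3n(C)c2=O)O1 | intermediate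
6 | 3-{2-[(2R,4R)-2,6-dimethyl-4-(2-methylprop-1-en-1-yl)-5-oxo-3,4,5,6-tetrahydro-2H-pyrano[3,2-c]quinolin-2-yl]ethylidene}-1-methylquinoline-2,4(1H,3H)-dione (same spatial arrangement as 5; the C2 descriptor changes by priority only) | CN1C(=O)C(=CC[C@]2(C)C[C@H](C=C(C)C)c3c(c4ccccc4n(C)c3=O)O2)C(=O)c2ccccc21 | intermediate (not isolated)
7 | target CNP0229685.7 (heptacyclic bis-quinolinone as described in step 3) | Cn1c(=O)c2c(c3ccccc31)OC(C)(C)[C@H]1[C@H]2C[C@]2(C)C[C@H]1c1c(c3ccccc3n(C)c1=O)O2 | target

**Totals**
Total step count: 3. Longest linear sequence: 3 (1 → 2 → 5 → 7); compound 3 enters twice.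

**Steps most likely to fail, with fallbacks**

Step 2 (highest risk). The enol of 3 may add 1,2 and end as a 2H-pyran after Knoevenagel/6π closure, or the remote δ-centre may form with low ee. The fallback sets out from 3 and comes back at 4. Conjugate 1,4-addition of 3 to commercial (E)-6-methylhepta-3,5-dien-2-one under chiral primary-amine iminium catalysis (the enantiomer of 1,2-diphenylethane-1,2-diamine that gives the R product, AcOH, THF; a warfarin-type Michael addition with the new centre next to the catalyst-bound carbon) gives 4-hydroxy-1-methyl-3-[(4R)-2-methyl-6-oxohept-2-en-4-yl]quinolin-2(1H)-one F2. Horner–Wadsworth–Emmons reaction of its methyl ketone with diethyl cyanomethylphosphonate (NaH, 2.2 equiv, THF) gives (5R)-5-(4-hydroxy-1-methyl-2-oxo-1,2-dihydroquinolin-3-yl)-3,7-dimethylocta-2,6-dienenitrile F3. Reduction with i-Bu2AlH (toluene, −78 °C, then aqueous acid) gives enal 4, which is closed to 5 with pyrrolidine/PhCO2H.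

Step 3. The alkylidene dione 6 may be intercepted by a second molecule of 3 (2:1 adduct) or stall before cycloaddition, and long heating could erode ee by retro-Michael cleavage. The fallback sets out from 5 and comes back at 6. Three-component condensation of 5, 3 and thiophenol (piperidine cat., EtOH, rt) gives the isolable sulfide 3-{2-[(2S,4R)-2,6-dimethyl-4-(2-methylprop-1-en-1-yl)-5-oxo-3,4,5,6-tetrahydro-2H-pyrano[3,2-c]quinolin-2-yl]-1-(phenylsulfanyl)ethyl}-4-hydroxy-1-methylquinolin-2(1H)-one F4, a masked form of 6. After purification it is heated alone in dilute toluene (110–140 °C, Et3N cat.); retro-thia-Michael loss of thiophenol releases 6 with no free 3 present, and the irreversible cycloaddition gives 7.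

Step 1. Prenal may give cyclic dimers by Michael/aldol paths and a low yield of the open trienal. The fallback sets out from 1 and comes back at 2. Horner–Wadsworth–Emmons olefination of 1 with diethyl (3-cyano-2-methylprop-2-en-1-yl)phosphonate (NaH, THF, 0 °C → rt) gives 3,7-dimethylocta-2,4,6-trienenitrile F1. Reduction with i-Bu2AlH (toluene, −78 °C, then aqueous acid) gives 2.

**Further compounds**
F1 | step 1 | 3,7-dimethylocta-2,4,6-trienenitrile (4E; 2E/2Z mixture) | CC(C)=C/C=C/C(C)=CC#N
F2 | step 2 | 4-hydroxy-1-methyl-3-[(4R)-2-methyl-6-oxohept-2-en-4-yl]quinolin-2(1H)-one | CC(=O)C[C@H](C=C(C)C)c1c(O)c2ccccc2n(C)c1=O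
F3 | step 2 | (5R)-5-(4-hydroxy-1-methyl-2-oxo-1,2-dihydroquinolin-3-yl)-3,7-dimethylocta-2,6-dienenitrile (2E/2Z mixture) | N#CC=C(C)C[C@H](C=C(C)C)c1c(O)c2ccccc2n(C)c1=O
F4 | step 3 | 3-{2-[(2S,4R)-2,6-dimethyl-4-(2-methylprop-1-en-1-yl)-5-oxo-3,4,5,6-tetrahydro-2H-pyrano[3,2-c]quinolin-2-yl]-1-(phenylsulfanyl)ethyl}-4-hydroxy-1-methylquinolin-2(1H)-one (sulfide carbon as a mixture) | Cn1c(=O)c(C(Sc2ccccc2)C[C@]2(C)C[C@H](C=C(C)C)c3c(c4ccccc4n(C)c3=O)O2)c(O)c2ccccc21
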